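Its constants are made up; the rest is arithmetic.

At the earliest times J lay in the flask as solid with none of it dissolved, D and Q stood at their charges, and I wanted to know who would be done before whom.

J 27 mM; Q 54.0 mM; D 5.40 mM; time 4.0 h

- how much E.Q there is at 4.0 h, in percent of the J charged
- concentration of E in solution at 4.0 h, in percent of saturation

    2 Q → Q2 (k1 = 0.47 L mol⁻¹ min⁻¹)
    J → G (k2 = 4.4 × 10⁻⁵ min⁻¹)
    E + Q → E.Q (k3 = 0.79 L mol⁻¹ min⁻¹)
    J ⇌ E, rate k4*(cs4 - [E]) while solid is left; crystals form when [E] > cs4 (cs4 = 11 mM, k4 = 0.088 min⁻¹)
    J + D → J.D (k5 = 6.5 L mol⁻¹ min⁻¹)

With J at its charge, D had a half-life of 3.95 min, far shorter than the run, so I booked its charge, 20.0% of the J, as J.D. Dissolved E settled next, within 7.65 min, and faster than the 19.7 min that Q needed to fall to half by dimerisation, so while solid lay in the flask I let E follow Q, from 67.4% of saturation at the charge of Q towards saturation as Q fell. I took the midpoint, 83.7%, as a plain estimate. At that level the solid needed about 2.28 h to dissolve, less than the run. G, with a half-life of 263 h, lay far beyond the run, so I booked none.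

Dividing the rate of E.Q by the rate at which Q went to Q2 removed time and gave a selectivity factor. From it came the crossing level, the fraction of its charge at which Q entered both routes equally fast: 14.3%. At the charge of Q the dimerisation took 87.5% of each portion of Q, more than E took, and below the crossing level E took the larger part. Dimerisation alone would leave 7.59% of Q at the asked time, and I took that figure as the lower end of my sum, though E consumed Q as well. Summing the shares from the charge down to that figure gave E.Q as 47.3% of the J, and the J left unbound stood as E at 80.2% of saturation.

The forecast differed from my figures with 48% and 75%, on the ground that “E stays near saturation until the solid runs out”. The simulation gave 47.1% and 80.6%.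

In this flask Q read 41.5% at 0.400 h, above the crossing level, with 71% of the dimerisation's turnover up to 4.00 h already behind it, and 8.04% at 2.00 h, below that level. For the neighbour flask charged with 14 mM of Q, the same reckoning put the crossing level at 62.3%, and E.Q held 23.6% of the Q charge in this flask against 49.6% in that neighbour.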